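The cycloheptane ring (C1 tertiary carbinol, C2 CH–O-angeloyl, C3 lactone O–CH, C4 ring-fusion CH, C5 CH2, C6 CHOH, C7 CHCH3) is cut into the triad C2–C3–C4, oxygenated at its centre, and the tetrad C5–C6–C7–C1. One (4+3) cycloaddition of a chiral 1-alkoxy-2-silyloxyallyl cation to a 2,3-disubstituted furan forms C4–C5 and C1–C2 and fixes C1 and C2. It exploits the 1,4-relation of the C1 hydroxyl and C5. The furan oxygen bridges them and stays as C1–OH after reductive C5–O cleavage. The precursors are furan 3 and the open-chain acetal enol silane 7. The rigid 8-oxabicyclo[3.2.1]octene then relays C3, C4, C6 and C7.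

Key step: step 5

Remark: the sense of induction in step 5 is assigned by analogy, and (E)-1-iodoprop-1-ene (31) is taken as a purchasable reagent.
Abbreviations: TBS = tert-butyldimethylsilyl; OR* = (1R)-1-(naphthalen-2-yl)ethoxy; O8 = the former furan oxygen. Locants C1–C7 are those of the first paragraph.

Step 1
Reactants: 1 methyl 3-methylfuran-2-carboxylate
Product: 2 (3-methylfuran-2-yl)methanol
Conditions: LiAlH4, Et2O, 0 °C
Reagents that add atoms: none
Why: Hydride reduction of the ester should give the furfuryl alcohol without touching the furan ring, and it creates no stereocentre.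

Step 2
Reactants: 2 (3-methylfuran-2-yl)methanol
Product: 3 tert-butyl(dimethyl)[(3-methylfuran-2-yl)methoxy]silane
Conditions: TBSCl, imidazole, CH2Cl2, 23 °C
Reagents that add atoms: tert-butyldimethylsilyl chloride, CC(C)(C)[Si](C)(C)Cl
Why: Silyl ether formation masks the primary alcohol (the later acyl carbon) as a group that keeps the furan electron-rich and is not ionised by a catalytic silyl triflate at low temperature.

Step 3
Reactants: 4 1,1-dimethoxypropan-2-one; 5 (1R)-1-(naphthalen-2-yl)ethanol
Product: 6 1-methoxy-1-[(1R)-1-(naphthalen-2-yl)ethoxy]propan-2-one (both epimers at the acetal carbon)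
Conditions: 4 (3 equiv), pyridinium p-toluenesulfonate (5 mol%), cyclohexane, 5 Å sieves, 60 °C
Reagents that add atoms: none
Why: Acid-catalysed transacetalisation with removal of methanol exchanges one methoxy group for the chiral alkoxy group, and the acetal carbon may form as both epimers because it becomes planar in step 5.

Step 4
Reactants: 6 1-methoxy-1-[(1R)-1-(naphthalen-2-yl)ethoxy]propan-2-one
Product: 7 triethyl({3-methoxy-3-[(1R)-1-(naphthalen-2-yl)ethoxy]prop-1-en-2-yl}oxy)silane
Conditions: LiN(i-Pr)2, Et3SiCl, THF, −78 °C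
Reagents that add atoms: chlorotriethylsilane, CC[Si](Cl)(CC)CC
Why: Kinetic deprotonation at the methyl group (the acetal C–H is hindered and flanked by two oxygen atoms) and O-silylation give the terminal enol silane, a standard enol silane formation that touches no stereocentre.

Step 5
Reactants: 3 tert-butyl(dimethyl)[(3-methylfuran-2-yl)methoxy]silane; 7 triethyl({3-methoxy-3-[(1R)-1-(naphthalen-2-yl)ethoxy]prop-1-en-2-yl}oxy)silane
Product: 9 (1R,2R,5S)-1-(TBSO-methyl)-7-methyl-2-OR*-8-oxabicyclo[3.2.1]oct-6-en-3-one (C2–O equatorial and anti to O8), via alkoxy-silyloxyallyl cation 8 (not isolated)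
Conditions: 3 (1.5 equiv), Me3SiOTf (10 mol%), CH2Cl2, −95 °C
Reagents that add atoms: none
Why: Me3SiOTf ionises the methoxy group of 7 to the W-shaped 1-alkoxy-2-silyloxyallyl cation 8, which adds across C2/C5 of furan 3 in a concerted but asynchronous [4π+2π] (4+3) cycloaddition, and silyl transfer from the resulting silyloxocarbenium ion to the next acetal frees ketone 9 and carries the chain. The closest known reaction type is the low-temperature (4+3) cycloaddition of chiral 1-arylethoxy-substituted silyloxyallyl cations with furans. The cycloheptene ring is closed by intermolecular cycloaddition (in the stepwise limit the second bond is a 7-exo-trig attack of the enol silane carbon C2 on the 2H-furanium ion), and the furan oxygen makes it the 8-oxabicyclo[3.2.1]octene. C1 and C5 are set together by suprafacial addition to the furan, C2–O is set equatorial (anti to O8) by the compact endo transition state of the W-cation, and the absolute sense comes from the (R)-1-(2-naphthyl)ethyl group. The step needs head-to-head regiochemistry (C4–C5 and C1–C2) and ring closure faster than proton loss from C5: the leading bond should join the two unhindered, orbital-matched termini (furan C5–H and the CH2 terminus of 8, as for heteroatom-substituted oxyallyl cations with 2-alkylfurans), because the 3-methyl group activates a furan C2 that is fully substituted and the bulky auxiliary shields C2 of the cation, and the donor-stabilised terminus then closes at −95 °C, where rearomatisation is slow.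

Step 6
Reactants: 9 (1R,2R,5S)-1-(TBSO-methyl)-7-methyl-2-OR*-8-oxabicyclo[3.2.1]oct-6-en-3-one; 10 tert-butyl bromoacetate
Product: 11 tert-butyl [(1R,2R,4R,5R)-1-(TBSO-methyl)-7-methyl-2-OR*-3-oxo-8-oxabicyclo[3.2.1]oct-6-en-4-yl]acetate (C4 arm axial and syn to O8)
Conditions: LiN(i-Pr)2, THF, −78 °C; DMPU, 10, −78 → −40 °C
Reagents that add atoms: none
Why: Kinetic enolisation away from the alkoxy-bearing C2 and SN2 alkylation of the lithium enolate should take place on the exo face (syn to O8), since the endo face is covered by the C6=C7 bridge and axial attack is stereoelectronically favoured, which places the acetate arm axial at C4.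

Step 7
Reactants: 11 tert-butyl [(1R,2R,4R,5R)-1-(TBSO-methyl)-7-methyl-2-OR*-3-oxo-8-oxabicyclo[3.2.1]oct-6-en-4-yl]acetate
Product: 12 tert-butyl [(1R,2S,3S,4S,5R)-3-hydroxy-1-(TBSO-methyl)-7-methyl-2-OR*-8-oxabicyclo[3.2.1]oct-6-en-4-yl]acetate (C3–OH axial and anti to O8)
Conditions: LiBH(s-Bu)3, THF, −78 °C; then H2O
Reagents that add atoms: none
Why: Ketone reduction by a bulky trialkylborohydride should deliver hydride along the equatorial trajectory from the exo side, because the endo side of C3 lies under the C6=C7 bridge, giving the axial alcohol at a temperature at which the epimerisable C4 centre is safe.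

Step 8
Reactants: 12 tert-butyl [(1R,2S,3S,4S,5R)-3-hydroxy-1-(TBSO-methyl)-7-methyl-2-OR*-8-oxabicyclo[3.2.1]oct-6-en-4-yl]acetate
Product: 14 tricyclic lactone (1R,2S,3R,4R,5R) in which a γ-lactone is cis-fused at C3–C4 of the oxabicyclooctene (C3–O and C4–CH2 both syn to O8), via axial C3 triflate 13 (not isolated)
Conditions: Tf2O, pyridine, CH2Cl2, −78 → 23 °C
Reagents that add atoms: trifluoromethanesulfonic anhydride, O=S(=O)(OS(=O)(=O)C(F)(F)F)C(F)(F)F (its atoms stay only in 13)
Why: Invertive lactonisation of a γ-sulfonyloxy ester: the axial triflate is antiperiplanar to the axial C4 arm, so the ester carbonyl oxygen displaces it from the exo face (5-exo-tet) and the dialkoxycarbenium ion sheds isobutene, which inverts C3 and gives the cis-fused lactone with C3–O syn to O8.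

Step 9
Reactants: 14 tricyclic lactone
Product: 16 (1R,2S,3R,4R,5S,6R,7R)-6-exo-hydroxy-7-endo-methyl tricyclic lactone, via exo C6 alkylborane 15 (not isolated)
Conditions: BH3·THF (1.2 equiv), THF, 0 °C; then H2O2, aq NaOAc, 0 °C
Reagents that add atoms: borane (as BH3·THF), B (boron stays only in 15); hydrogen peroxide, OO
Why: Hydroboration–oxidation of the strained trisubstituted alkene should put boron on the less substituted C6 and add H and B syn from the exo face, so that C6–OH is exo and the C7 methyl group is pushed endo, while borane reduces the lactone far more slowly.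

Step 10
Reactants: 16 6-exo-hydroxy-7-endo-methyl tricyclic lactone
Product: 18 (1R,2S,3R,4S,5S,7R)-7-exo-methyl-6-oxo tricyclic lactone, via endo-methyl ketone 17 (not isolated)
Conditions: Dess–Martin periodinane, CH2Cl2, 23 °C; aq NaHCO3 wash; crude 17, DBU (0.2 equiv), CH2Cl2, 23 °C
Reagents that add atoms: none
Why: Dess–Martin oxidation gives the C6 ketone, whose only enolisable position is C7 (C5 is a bridgehead), and base-mediated equilibration should move the methyl group from the crowded endo position (syn-pentane contact with the equatorial C2 alkoxy group) to the exo position syn to O8, which is the C7 configuration of the target.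

Step 11
Reactants: 18 7-exo-methyl-6-oxo tricyclic lactone
Product: 19 (1R,2S,3R,4S,7R)-hydroxy ketone: cis-fused cycloheptane γ-lactone bearing C1–OH and C1–CH2OTBS and C2–OR* and C6=O and C7–CH3
Conditions: SmI2 (2.5 equiv), THF–MeOH, −78 °C
Reagents that add atoms: none
Why: Two-electron reduction of the α-alkoxy ketone by SmI2 (ketyl formation, expulsion of the α-oxygen as alkoxide, protonation of the samarium enolate) cleaves only the C5–O8 bond, as known for 7-oxanorbornan-2-ones of like geometry, which turns C5 into CH2 and frees the C1 tertiary alcohol with its configuration kept.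

Step 12
Reactants: 19 hydroxy ketone
Product: 20 (1R,2S,3R,4S,6R,7S)-1,6-diol (C6–OH anti to C1–OH and trans to C7–CH3)
Conditions: Me4NBH(OAc)3, MeCN–AcOH, −25 °C
Reagents that add atoms: none
Why: In this Evans–Saksena reduction the C1 hydroxyl binds the triacetoxyborohydride and hydride is delivered within the complex to the same face of the C6 carbonyl, which should give the 1,3-anti diol and leave the lactone untouched.

Step 13
Reactants: 20 1,6-diol
Product: 21 C6-O-TBS ether of 20
Conditions: TBSOTf (1.1 equiv), 2,6-lutidine, CH2Cl2, −78 °C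
Reagents that add atoms: tert-butyldimethylsilyl trifluoromethanesulfonate, CC(C)(C)[Si](C)(C)OS(=O)(=O)C(F)(F)F
Why: Silyl ether formation at low temperature should take the secondary C6 alcohol and leave the far more hindered tertiary C1 alcohol free.

Step 14
Reactants: 21 C6-O-TBS ether
Product: 24 α-methylene lactone (1R,2S,3R,4S,6R,7S), via Mannich base 22 (not isolated), via trimethylammonium iodide 23 (not isolated)
Conditions: LiN(i-Pr)2 (2.5 equiv), THF, −78 °C; CH2=NMe2+ I−, −78 → 0 °C; MeI, MeOH, 23 °C; aq NaHCO3, CH2Cl2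
Reagents that add atoms: Eschenmoser's salt, C=[N+](C)C.[I-]; iodomethane, CI (its carbon stays only in 23)
Why: α-Methylenation of the lactone by Mannich reaction of its lithium enolate (the extra base carries the C1 alkoxide along), exhaustive methylation and E1cB loss of trimethylamine, in which the transient stereocentre at the lactone α-carbon is destroyed again.

Step 15
Reactants: 24 α-methylene lactone
Product: 25 C2 alcohol (1R,2S,3R,4S,6R,7S)
Conditions: DDQ, CH2Cl2–H2O (pH 7 buffer), 0 → 23 °C
Reagents that add atoms: none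
Why: Oxidative cleavage of a (2-naphthyl)methyl-type ether by DDQ (hydride abstraction at the electron-rich naphthylic C–H, then hydrolysis of the oxocarbenium ion) frees the C2 alcohol with retention and spares the silyl ethers and the α-methylene lactone, which hydrogenolysis would not.

Step 16
Reactants: 25 C2 alcohol; 26 angelic acid ((Z)-2-methylbut-2-enoic acid)
Product: 28 C2 angelate, via mixed anhydride 27 (not isolated)
Conditions: 26, 2,4,6-trichlorobenzoyl chloride, Et3N, toluene, 23 °C; then 25, 80 °C
Reagents that add atoms: 2,4,6-trichlorobenzoyl chloride, O=C(Cl)c1c(Cl)cc(Cl)cc1Cl (its atoms stay only in 27)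
Why: Yamaguchi-type esterification through the mixed anhydride without a nucleophilic catalyst is the usual way to acylate hindered alcohols by angelic acid without Z to E isomerisation, and the tertiary C1 alcohol should not compete.

Step 17
Reactants: 28 C2 angelate
Product: 29 primary alcohol (C1–CH2OH, C6–OTBS kept)
Conditions: HF·pyridine, pyridine, THF, 0 °C
Reagents that add atoms: none
Why: Buffered fluoride desilylation should remove the primary silyl ether faster than the secondary one, which is flanked by the C7 methyl branch.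

Step 18
Reactants: 29 primary alcohol
Product: 30 α-hydroxy aldehyde (C1–CHO, 1S)
Conditions: Dess–Martin periodinane, CH2Cl2, 0 → 23 °C
Reagents that add atoms: none
Why: Dess–Martin oxidation takes the primary alcohol to the aldehyde, the tertiary alcohol cannot be oxidised, and C1 carries no hydrogen, so neither epimerisation nor β-elimination of the angelate is possible.

Step 19
Reactants: 30 α-hydroxy aldehyde; 31 (E)-1-iodoprop-1-ene
Product: 32 (E)-allylic alcohol (both epimers at the new carbinol carbon)
Conditions: CrCl2 (6 equiv), NiCl2 (2 mol%), DMSO, 23 °C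
Reagents that add atoms: none
Why: In the Nozaki–Hiyama–Kishi coupling the alkenylchromium species forms with retention of the E geometry and adds only to aldehydes, so lactone, angelate and free hydroxyl are tolerated, and the new carbinol centre is erased in step 20.

Step 20
Reactants: 32 (E)-allylic alcohol
Product: 33 C6-O-TBS ether of the target
Conditions: Dess–Martin periodinane, CH2Cl2, 0 → 23 °C
Reagents that add atoms: none
Why: Dess–Martin oxidation of the only oxidisable hydroxyl group gives the (E)-but-2-enoyl ketone under neutral conditions that leave the alkene geometries and the α-ketol unchanged.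

Step 21
Reactants: 33 C6-O-TBS ether of the target
Product: 34 CNP0149130.1 (target, 1S,2S,3R,4S,6R,7S)
Conditions: HF·pyridine, THF, 0 → 23 °C
Reagents that add atoms: none
Why: Acidic fluoride desilylation cleaves the last silyl ether without base, so α-methylene lactone, enone, angelate and α-ketol never meet an alkoxide, and no stereocentre is touched.

Compound list
1 | methyl 3-methylfuran-2-carboxylate | COC(=O)c1occc1C | starting material
2 | (3-methylfuran-2-yl)methanol | OCc1occc1C | intermediate
3 | tert-butyl(dimethyl)[(3-methylfuran-2-yl)methoxy]silane | CC(C)(C)[Si](C)(C)OCc1occc1C | intermediate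
4 | 1,1-dimethoxypropan-2-one | CC(=O)C(OC)OC | starting material
5 | (1R)-1-(naphthalen-2-yl)ethanol | C[C@@H](O)c1ccc2ccccc2c1 | starting material
6 | 1-methoxy-1-[(1R)-1-(naphthalen-2-yl)ethoxy]propan-2-one, both acetal epimers | CC(=O)C(OC)O[C@H](C)c1ccc2ccccc2c1 | intermediate
7 | triethyl({3-methoxy-3-[(1R)-1-(naphthalen-2-yl)ethoxy]prop-1-en-2-yl}oxy)silane | C=C(O[Si](CC)(CC)CC)C(OC)O[C@H](C)c1ccc2ccccc2c1 | intermediate
8 | 1-[(1R)-1-(naphthalen-2-yl)ethoxy]-2-(triethylsilyloxy)allyl cation (triflate as counterion) | C=C(O[Si](CC)(CC)CC)C=[O+][C@H](C)c1ccc2ccccc2c1 | intermediate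
9 | (1R,2R,5S)-1-(TBSO-methyl)-7-methyl-2-OR*-8-oxabicyclo[3.2.1]oct-6-en-3-one, C2–O equatorial | O=C1C[C@H]2C=C(C)[C@@](O2)(CO[Si](C)(C)C(C)(C)C)[C@H]1O[C@H](C)c3ccc4ccccc4c3 | intermediate
10 | tert-butyl bromoacetate | CC(C)(C)OC(=O)CBr | starting material
11 | tert-butyl [(1R,2R,4R,5R)-1-(TBSO-methyl)-7-methyl-2-OR*-3-oxo-8-oxabicyclo[3.2.1]oct-6-en-4-yl]acetate, C4 arm axial | O=C1[C@H](CC(=O)OC(C)(C)C)[C@H]2C=C(C)[C@@](O2)(CO[Si](C)(C)C(C)(C)C)[C@H]1O[C@H](C)c3ccc4ccccc4c3 | intermediate
12 | (1R,2S,3S,4S,5R)-3-axial alcohol of 11 | O[C@H]1[C@H](CC(=O)OC(C)(C)C)[C@H]2C=C(C)[C@@](O2)(CO[Si](C)(C)C(C)(C)C)[C@H]1O[C@H](C)c3ccc4ccccc4c3 | intermediate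
13 | C3 axial triflate of 12 | O=S(=O)(O[C@H]1[C@H](CC(=O)OC(C)(C)C)[C@H]2C=C(C)[C@@](O2)(CO[Si](C)(C)C(C)(C)C)[C@H]1O[C@H](C)c3ccc4ccccc4c3)C(F)(F)F | intermediate
14 | tricyclic lactone (1R,2S,3R,4R,5R), γ-lactone cis-fused at C3–C4, syn to O8 | C1C(=O)O[C@@H]2[C@H]1[C@H]3C=C(C)[C@@](O3)(CO[Si](C)(C)C(C)(C)C)[C@H]2O[C@H](C)c4ccc5ccccc5c4 | intermediate
15 | C6-exo alkylborane of 14 (C7 methyl endo) | C1C(=O)O[C@@H]2[C@H]1[C@H]3[C@H](B)[C@@H](C)[C@@](O3)(CO[Si](C)(C)C(C)(C)C)[C@H]2O[C@H](C)c4ccc5ccccc5c4 | intermediate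
16 | (1R,2S,3R,4R,5S,6R,7R)-6-exo-hydroxy-7-endo-methyl tricyclic lactone | C1C(=O)O[C@@H]2[C@H]1[C@H]3[C@H](O)[C@@H](C)[C@@](O3)(CO[Si](C)(C)C(C)(C)C)[C@H]2O[C@H](C)c4ccc5ccccc5c4 | intermediate
17 | (7S)-7-endo-methyl-6-oxo tricyclic lactone | C1C(=O)O[C@@H]2[C@H]1[C@H]3C(=O)[C@@H](C)[C@@](O3)(CO[Si](C)(C)C(C)(C)C)[C@H]2O[C@H](C)c4ccc5ccccc5c4 | intermediate
18 | (1R,2S,3R,4S,5S,7R)-7-exo-methyl-6-oxo tricyclic lactone | C1C(=O)O[C@@H]2[C@H]1[C@H]3C(=O)[C@H](C)[C@@](O3)(CO[Si](C)(C)C(C)(C)C)[C@H]2O[C@H](C)c4ccc5ccccc5c4 | intermediate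
19 | (1R,2S,3R,4S,7R)-hydroxy ketone, cis-fused cycloheptane γ-lactone | C1C(=O)O[C@@H]2[C@H]1CC(=O)[C@H](C)[C@@](O)(CO[Si](C)(C)C(C)(C)C)[C@H]2O[C@H](C)c3ccc4ccccc4c3 | intermediate
20 | (1R,2S,3R,4S,6R,7S)-1,6-anti diol | C1C(=O)O[C@@H]2[C@H]1C[C@@H](O)[C@H](C)[C@@](O)(CO[Si](C)(C)C(C)(C)C)[C@H]2O[C@H](C)c3ccc4ccccc4c3 | intermediate
21 | C6-O-TBS ether of 20 | C1C(=O)O[C@@H]2[C@H]1C[C@@H](O[Si](C)(C)C(C)(C)C)[C@H](C)[C@@](O)(CO[Si](C)(C)C(C)(C)C)[C@H]2O[C@H](C)c3ccc4ccccc4c3 | intermediate
22 | α-(dimethylaminomethyl) lactone, α-carbon undefined | CN(C)CC1C(=O)O[C@@H]2[C@H]1C[C@@H](O[Si](C)(C)C(C)(C)C)[C@H](C)[C@@](O)(CO[Si](C)(C)C(C)(C)C)[C@H]2O[C@H](C)c3ccc4ccccc4c3 | intermediate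
23 | trimethylammonium iodide of 22 | C[N+](C)(C)CC1C(=O)O[C@@H]2[C@H]1C[C@@H](O[Si](C)(C)C(C)(C)C)[C@H](C)[C@@](O)(CO[Si](C)(C)C(C)(C)C)[C@H]2O[C@H](C)c3ccc4ccccc4c3.[I-] | intermediate
24 | α-methylene lactone with C2–OR* | C=C1C(=O)O[C@@H]2[C@H]1C[C@@H](O[Si](C)(C)C(C)(C)C)[C@H](C)[C@@](O)(CO[Si](C)(C)C(C)(C)C)[C@H]2O[C@H](C)c3ccc4ccccc4c3 | intermediate
25 | C2 alcohol | C=C1C(=O)O[C@@H]2[C@H]1C[C@@H](O[Si](C)(C)C(C)(C)C)[C@H](C)[C@@](O)(CO[Si](C)(C)C(C)(C)C)[C@H]2O | intermediate
26 | angelic acid, (Z)-2-methylbut-2-enoic acid | C/C=C(/C)C(=O)O | starting material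
27 | angelic 2,4,6-trichlorobenzoic anhydride | C/C=C(/C)C(=O)OC(=O)c1c(Cl)cc(Cl)cc1Cl | intermediate
28 | C2 angelate, bis-TBS ether | C=C1C(=O)O[C@@H]2[C@H]1C[C@@H](O[Si](C)(C)C(C)(C)C)[C@H](C)[C@@](O)(CO[Si](C)(C)C(C)(C)C)[C@H]2OC(=O)/C(C)=C\C | intermediate
29 | primary alcohol, C6–OTBS | C=C1C(=O)O[C@@H]2[C@H]1C[C@@H](O[Si](C)(C)C(C)(C)C)[C@H](C)[C@@](O)(CO)[C@H]2OC(=O)/C(C)=C\C | intermediate
30 | α-hydroxy aldehyde | C=C1C(=O)O[C@@H]2[C@H]1C[C@@H](O[Si](C)(C)C(C)(C)C)[C@H](C)[C@@](O)(C=O)[C@H]2OC(=O)/C(C)=C\C | intermediate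
31 | (E)-1-iodoprop-1-ene | C/C=C/I | starting material
32 | (E)-allylic alcohol, both carbinol epimers | C=C1C(=O)O[C@@H]2[C@H]1C[C@@H](O[Si](C)(C)C(C)(C)C)[C@H](C)[C@@](O)(C(O)/C=C/C)[C@H]2OC(=O)/C(C)=C\C | intermediate
33 | C6-O-TBS ether of the target | C=C1C(=O)O[C@@H]2[C@H]1C[C@@H](O[Si](C)(C)C(C)(C)C)[C@H](C)[C@@](O)(C(=O)/C=C/C)[C@H]2OC(=O)/C(C)=C\C | intermediate
34 | CNP0149130.1 | C=C1C(=O)O[C@@H]2[C@H]1C[C@@H](O)[C@H](C)[C@@](O)(C(=O)/C=C/C)[C@H]2OC(=O)/C(C)=C\C | target

Total step count: 21. Longest linear sequence: 19 steps (1, 2, 5–21).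

Steps most likely to fail

**Step 5.** Three things may go wrong:
- erosion of the head-to-head regiochemistry, because the second bond joins two crowded carbons;
- proton loss from C5 after the first bond, which restores the furan instead of closing the ring;
- acid-induced ionisation of the furfuryl silyl ether.

The fallback sets out from 5 and 3 and comes back at 9. It makes the same oxyallyl unit under basic, Lewis-acid-free conditions.
- Alcohol 5 is O-alkylated with epichlorohydrin (NaH, DMF) to the glycidyl ether F1.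
- F1 is opened with LiCl/AcOH to the chlorohydrin F2.
- F2 is oxidised with Dess–Martin periodinane to the 1-chloro-3-alkoxypropan-2-one F3.
- Dehydrochlorination of F3 by Et3N in CF3CH2OH in the presence of furan 3 generates the alkoxy-stabilised oxyallyl species, which should be trapped in a (4+3) cycloaddition to 9. Any minor diastereomers would be removed by chromatography.

**Step 8.** Antiperiplanar E2 loss of the axial triflate towards C2 may compete with substitution, or the neutral ester may participate too slowly.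

The fallback sets out from 12 and comes back at 14. It swaps neutral-ester participation for carboxylate displacement under redox condensation.
- The tert-butyl ester is cleaved with Me3SiOTf/2,6-lutidine followed by water to give the hydroxy acid F4.
- F4 is closed by Mitsunobu lactonisation (PPh3, diisopropyl azodicarboxylate, THF) with inversion at C3.

**Step 16.** Acylation of the C2 hydroxyl next to the quaternary C1 may be slow, and the angelate may isomerise from Z to E on prolonged heating.

The fallback sets out from 25 and comes back at 28. It builds the Z alkene only after the ester bond exists.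
- 25 is esterified under forcing carbodiimide/DMAP conditions with 2-[bis(2,2,2-trifluoroethoxy)phosphoryl]propanoic acid, which has no alkene to isomerise, to give the phosphonopropionate F5.
- A Still–Gennari olefination of F5 with acetaldehyde (KN(SiMe3)2, 18-crown-6, THF, −78 °C) should give the Z-trisubstituted enoate.

Further compounds
F1 | step 5 | 2-({(1R)-1-(naphthalen-2-yl)ethoxy}methyl)oxirane, both epoxide epimers | C[C@@H](OCC1CO1)c2ccc3ccccc3c2
F2 | step 5 | 1-chloro-3-[(1R)-1-(naphthalen-2-yl)ethoxy]propan-2-ol, both carbinol epimers | C[C@@H](OCC(O)CCl)c1ccc2ccccc2c1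
F3 | step 5 | 1-chloro-3-[(1R)-1-(naphthalen-2-yl)ethoxy]propan-2-one | C[C@@H](OCC(=O)CCl)c1ccc2ccccc2c1
F4 | step 8 | [(1R,2S,3S,4S,5R)-3-hydroxy-1-(TBSO-methyl)-7-methyl-2-OR*-8-oxabicyclo[3.2.1]oct-6-en-4-yl]acetic acid | O[C@H]1[C@H](CC(=O)O)[C@H]2C=C(C)[C@@](O2)(CO[Si](C)(C)C(C)(C)C)[C@H]1O[C@H](C)c3ccc4ccccc4c3
F5 | step 16 | C2 2-[bis(2,2,2-trifluoroethoxy)phosphoryl]propanoate of 25 | C=C1C(=O)O[C@@H]2[C@H]1C[C@@H](O[Si](C)(C)C(C)(C)C)[C@H](C)[C@@](O)(CO[Si](C)(C)C(C)(C)C)[C@H]2OC(=O)C(C)P(=O)(OCC(F)(F)F)OCC(F)(F)F
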